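**Retrosynthetic overview**

- The butenolide (ring atoms O1, C2(=O), C3(Me), C4(H), C5; exocyclic carbon C1', chain C2'–C9') is the only ring that is built, and it is built last. It is opened at C4–C5 to an acyclic (Z)-alk-1-enyl ester of (Z)-3-iodo-2-methylacrylic acid, which is closed by a 5-exo Heck cyclisation.
- Enabling feature: O1 is an enol-ester oxygen joining the acyl carbon C2 to the ylidene carbon C5. The C3=C4 unit (as a Z-alkenyl iodide) and the C5=C1' alkene (as a Z-enol ester) are therefore already linked through C2–O1 in a five-atom chain, and the syn-insertion/syn-elimination sequence should turn the Z-enol ester into the 5E-ylidene.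
- The enol ester comes from ruthenium-catalysed anti-Markovnikov addition of the iodo acid (from propargyl alcohol by carbomagnesiation–iodination and oxidation) to a terminal alkyne.
- The alkyne comes from Ohira–Bestmann homologation of an α-methyl aldehyde. Its C3'–C4' bond is made by Negishi coupling of the zinc reagent of (R)-3-bromo-2-methylpropan-1-ol (source of the only stereocentre) with an (E,E)-dienyl iodide.
- The dienyl iodide comes from Takai and Wittig olefinations of a furylpropanal, itself made by B-alkyl Suzuki coupling of 4-bromo-2-(furan-3-ylmethyl)furan. Both furan rings are bought and joined by organolithium addition and ionic hydrogenation.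

Key step: step 15

Assumption: the target is read as the (5E)-ylidene isomer (side chain cis to C4–H, trans to O1) with a (2'S) methyl-bearing centre and a (4'E,6'E)-diene.

**Route**

Step 1
Reactants: 1 3-bromofuran; 2 4-bromofuran-2-carbaldehyde
Product: 4 (4-bromofuran-2-yl)(furan-3-yl)methanol (racemic), via furan-3-yllithium 3 (not isolated)
Conditions: n-BuLi, THF, −78 °C; then 2, −78 °C; H2O
Reagents that add atoms: none
Why: Bromine–lithium exchange at −78 °C gives furan-3-yllithium, which undergoes 1,2-addition to the aldehyde far faster than it exchanges with the ring bromide of 2; the racemic carbinol centre is removed in step 2.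

Step 2
Reactants: 4 (4-bromofuran-2-yl)(furan-3-yl)methanol
Product: 5 4-bromo-2-(furan-3-ylmethyl)furan
Conditions: Et3SiH, TFA, CH2Cl2, −20 → 0 °C
Reagents that add atoms: none
Why: Ionic hydrogenation, in which the doubly heteroaryl-stabilised carbocation is trapped by hydride from the silane; low temperature and excess silane should suppress Friedel–Crafts oligomerisation.

Step 3
Reactants: 5 4-bromo-2-(furan-3-ylmethyl)furan; 6 3,3-diethoxyprop-1-ene
Product: 8 4-(3,3-diethoxypropyl)-2-(furan-3-ylmethyl)furan, via B-(3,3-diethoxypropyl)-9-BBN 7 (not isolated)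
Conditions: 6, 9-BBN, THF, 0 °C → rt; then 5, PdCl2(dppf) (5 mol%), aq. K3PO4, DMF, 60 °C
Reagents that add atoms: none
Why: B-alkyl Suzuki–Miyaura coupling, with anti-Markovnikov hydroboration of the terminal alkene and transfer of the primary alkyl group to the furyl bromide; the acetal masks the aldehyde.

Step 4
Reactants: 8 4-(3,3-diethoxypropyl)-2-(furan-3-ylmethyl)furan
Product: 9 3-[5-(furan-3-ylmethyl)furan-3-yl]propanal
Conditions: PPTS (cat.), acetone–H2O, 50 °C
Reagents that add atoms: water, O
Why: Mild acid-catalysed acetal hydrolysis under conditions that 2,4-dialkylfurans should tolerate.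

Step 5
Reactants: 9 3-[5-(furan-3-ylmethyl)furan-3-yl]propanal
Product: 10 (2E)-5-[5-(furan-3-ylmethyl)furan-3-yl]-2-methylpent-2-enal
Conditions: Ph3P=C(CH3)CHO, toluene, 90 °C
Reagents that add atoms: 2-(triphenylphosphoranylidene)propanal, CC(C=O)=P(c1ccccc1)(c1ccccc1)c1ccccc1
Why: Wittig olefination with a stabilised formyl ylide, which should give the (E)-2-methylenal and reacts only sluggishly with the enal product.

Step 6
Reactants: 10 (2E)-5-[5-(furan-3-ylmethyl)furan-3-yl]-2-methylpent-2-enal
Product: 11 2-(furan-3-ylmethyl)-4-[(3E,5E)-6-iodo-4-methylhexa-3,5-dien-1-yl]furan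
Conditions: CHI3, CrCl2, THF, 0 °C → rt, dark
Reagents that add atoms: iodoform, IC(I)I
Why: Takai olefination, in which the geminal dichromium reagent adds to the aldehyde and eliminates to the (E)-alkenyl iodide without touching the trisubstituted alkene.

Step 7
Reactants: 12 (R)-3-bromo-2-methylpropan-1-ol
Product: 13 (R)-(3-bromo-2-methylpropoxy)(tert-butyl)dimethylsilane
Conditions: TBSCl, imidazole, CH2Cl2, 0 °C → rt
Reagents that add atoms: tert-butyldimethylsilyl chloride, CC(C)(C)[Si](C)(C)Cl
Why: Standard silylation of a primary alcohol; the stereocentre is not involved.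

Step 8
Reactants: 13 (R)-(3-bromo-2-methylpropoxy)(tert-butyl)dimethylsilane; 11 2-(furan-3-ylmethyl)-4-[(3E,5E)-6-iodo-4-methylhexa-3,5-dien-1-yl]furan
Product: 15 tert-butyl{[(2S,4E,6E)-9-[5-(furan-3-ylmethyl)furan-3-yl]-2,6-dimethylnona-4,6-dien-1-yl]oxy}dimethylsilane, via alkylzinc bromide 14 (not isolated)
Conditions: 13, Zn dust, I2 (5 mol%), DMA, 80 °C; then 11, Pd(PPh3)4 (5 mol%), DMA–THF, 40 °C
Reagents that add atoms: none
Why: Negishi coupling, in which zinc inserts into the primary C–Br bond and the alkylzinc couples with the (E)-alkenyl iodide on zerovalent palladium with retention of alkene geometry; the stereocentre is β to zinc and cannot epimerise (its descriptor changes from R to S only through the priority change).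

Step 9
Reactants: 15 the silyl ether from step 8
Product: 16 (2S,4E,6E)-9-[5-(furan-3-ylmethyl)furan-3-yl]-2,6-dimethylnona-4,6-dien-1-ol
Conditions: TBAF, THF, 0 °C → rt
Reagents that add atoms: none
Why: Fluoride cleavage of the primary silyl ether; nothing else in the molecule is fluoride-labile.

Step 10
Reactants: 16 (2S,4E,6E)-9-[5-(furan-3-ylmethyl)furan-3-yl]-2,6-dimethylnona-4,6-dien-1-ol
Product: 17 (2S,4E,6E)-9-[5-(furan-3-ylmethyl)furan-3-yl]-2,6-dimethylnona-4,6-dienal
Conditions: Dess–Martin periodinane, NaHCO3, CH2Cl2, 0 °C → rt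
Reagents that add atoms: none
Why: Buffered Dess–Martin oxidation, which is non-basic and should not enolise the α-methyl aldehyde.

Step 11
Reactants: 17 (2S,4E,6E)-9-[5-(furan-3-ylmethyl)furan-3-yl]-2,6-dimethylnona-4,6-dienal
Product: 18 2-(furan-3-ylmethyl)-4-[(3E,5E,8S)-4,8-dimethyldeca-3,5-dien-9-yn-1-yl]furan
Conditions: dimethyl (1-diazo-2-oxopropyl)phosphonate, K2CO3, MeOH, 0 °C → rt
Reagents that add atoms: dimethyl (1-diazo-2-oxopropyl)phosphonate, CC(=O)C(=[N+]=[N-])P(=O)(OC)OC
Why: Ohira–Bestmann (Seyferth–Gilbert) homologation, in which the diazomethylphosphonate anion adds to the aldehyde and the alkylidene carbene rearranges to the terminal alkyne; the mild carbonate/methanol conditions are expected to preserve the α-methyl stereocentre.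

Step 12
Reactants: 19 prop-2-yn-1-ol
Product: 21 (Z)-3-iodo-2-methylprop-2-en-1-ol, via oxamagnesacycle 20 (not isolated)
Conditions: MeMgBr (2.5 equiv), CuI (10 mol%), THF, −10 °C → rt; then I2, −78 → 0 °C
Reagents that add atoms: methylmagnesium bromide, C[Mg]Br; iodine, II
Why: Copper-catalysed carbomagnesiation of the magnesium alkoxide delivers methyl to C2 and magnesium to C3 in an anti sense through a five-membered chelate, and iodinolysis with retention gives the (Z)-iodoalkene.

Step 13
Reactants: 21 (Z)-3-iodo-2-methylprop-2-en-1-ol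
Product: 23 (Z)-3-iodo-2-methylprop-2-enoic acid, via (Z)-3-iodo-2-methylprop-2-enal 22 (not isolated)
Conditions: TEMPO (20 mol%), PhI(OAc)2 (2.2 equiv), MeCN–H2O, rt
Reagents that add atoms: water, O
Why: Oxoammonium-mediated oxidation of the allylic alcohol through the aldehyde hydrate to the acid, which should leave the alkenyl iodide and its Z geometry intact.

Step 14
Reactants: 18 the terminal alkyne from step 11; 23 (Z)-3-iodo-2-methylprop-2-enoic acid
Product: 24 (1Z,3S,5E,7E)-10-[5-(furan-3-ylmethyl)furan-3-yl]-3,7-dimethyldeca-1,5,7-trien-1-yl (2Z)-3-iodo-2-methylprop-2-enoate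
Conditions: Ru(η3-2-methylallyl)2(dppb) (5 mol%), toluene, 50 °C
Reagents that add atoms: none
Why: Ruthenium-catalysed anti-Markovnikov addition of a carboxylic acid to a terminal alkyne, in which carboxylate attack at the α-carbon of a ruthenium vinylidene and protonolysis give the (Z)-alk-1-enyl ester; the alkenyl iodide should be inert to divalent ruthenium.

Step 15
Reactants: 24 the (Z)-enol ester from step 14
Product: 25 (5E)-5-[(2S,4E,6E)-9-[5-(furan-3-ylmethyl)furan-3-yl]-2,6-dimethylnona-4,6-dien-1-ylidene]-3-methylfuran-2(5H)-one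
Conditions: Pd(OAc)2 (10 mol%), PPh3 (20 mol%), Ag2CO3 (1.5 equiv), MeCN, 60 °C, dark
Reagents that add atoms: none
Why: Proposed new method: oxidative addition of zerovalent palladium into the C4–I bond gives a (Z)-alkenylpalladium iodide that Ag2CO3 ionises; the cationic alkenylpalladium then inserts the enol-ester alkene C5=C1' in the 5-exo-trig mode through the s-cis ester rotamer, C4 migrating to the oxygen-bearing carbon C5 so that the C4–C5 bond and the lactone ring form together, and syn-β-hydride elimination of H5 releases the 5-ylidenebutenolide. The closest known reaction types are the 5-exo Heck cyclisations of N-vinyl 2-halobenzamides to 3-alkylidene-isoindolinones and the α-selective Heck arylation of vinyl esters, enol ethers and enamides under halide-free conditions; an ester-tethered closure onto a 1,2-disubstituted enol ester is not established. No stereocentre is created: syn-carbopalladation across the (Z)-enol ester, rotation by 120° about C5–C1' and syn-elimination of H5–Pd place C2' cis to C4 and H1' cis to O1, which is the (5E) isomer, whereas an (E)-enol ester would give (5Z). The step needs 5-exo rather than 6-endo closure, secured by the five-atom tether and by the charge-controlled preference of cationic palladium for the oxygen-bearing alkene carbon. It also needs loss of H5 rather than of the tertiary hydrogen at C2' or of the C5–O1 carboxylate: H5 is allylic and α to oxygen and its loss creates the conjugated dienolide, the lactone ring holds the acyl carbonyl away from palladium so that chelation-assisted β-acyloxy elimination cannot occur, and silver carbonate removes palladium hydride quickly, which should also protect the (5E) geometry, the diene and the C2' stereocentre from re-addition.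

**Compound list**

1 | 3-bromofuran | Brc1ccoc1 | starting material
2 | 4-bromofuran-2-carbaldehyde | O=Cc1cc(Br)co1 | starting material
3 | furan-3-yllithium | [Li]c1ccoc1 | intermediate (not isolated)
4 | (4-bromofuran-2-yl)(furan-3-yl)methanol (racemic) | OC(c1cc(Br)co1)c1ccoc1 | intermediate
5 | 4-bromo-2-(furan-3-ylmethyl)furan | Brc1coc(Cc2ccoc2)c1 | intermediate
6 | 3,3-diethoxyprop-1-ene | C=CC(OCC)OCC | starting material
7 | 9-(3,3-diethoxypropyl)-9-borabicyclo[3.3.1]nonane | CCOC(CCB1C2CCCC1CCC2)OCC | intermediate (not isolated)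
8 | 4-(3,3-diethoxypropyl)-2-(furan-3-ylmethyl)furan | CCOC(CCc1coc(Cc2ccoc2)c1)OCC | intermediate
9 | 3-[5-(furan-3-ylmethyl)furan-3-yl]propanal | O=CCCc1coc(Cc2ccoc2)c1 | intermediate
10 | (2E)-5-[5-(furan-3-ylmethyl)furan-3-yl]-2-methylpent-2-enal | O=C/C(C)=C/CCc1coc(Cc2ccoc2)c1 | intermediate
11 | 2-(furan-3-ylmethyl)-4-[(3E,5E)-6-iodo-4-methylhexa-3,5-dien-1-yl]furan | I/C=C/C(C)=C/CCc1coc(Cc2ccoc2)c1 | intermediate
12 | (R)-3-bromo-2-methylpropan-1-ol | OC[C@@H](C)CBr | starting material
13 | (R)-(3-bromo-2-methylpropoxy)(tert-butyl)dimethylsilane | CC(C)(C)[Si](C)(C)OC[C@@H](C)CBr | intermediate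
14 | bromo{(2R)-3-[(tert-butyldimethylsilyl)oxy]-2-methylpropyl}zinc | CC(C)(C)[Si](C)(C)OC[C@@H](C)C[Zn]Br | intermediate (not isolated)
15 | tert-butyl{[(2S,4E,6E)-9-[5-(furan-3-ylmethyl)furan-3-yl]-2,6-dimethylnona-4,6-dien-1-yl]oxy}dimethylsilane | CC(C)(C)[Si](C)(C)OC[C@@H](C)C/C=C/C(C)=C/CCc1coc(Cc2ccoc2)c1 | intermediate
16 | (2S,4E,6E)-9-[5-(furan-3-ylmethyl)furan-3-yl]-2,6-dimethylnona-4,6-dien-1-ol | OC[C@@H](C)C/C=C/C(C)=C/CCc1coc(Cc2ccoc2)c1 | intermediate
17 | (2S,4E,6E)-9-[5-(furan-3-ylmethyl)furan-3-yl]-2,6-dimethylnona-4,6-dienal | O=C[C@@H](C)C/C=C/C(C)=C/CCc1coc(Cc2ccoc2)c1 | intermediate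
18 | 2-(furan-3-ylmethyl)-4-[(3E,5E,8S)-4,8-dimethyldeca-3,5-dien-9-yn-1-yl]furan | C#C[C@@H](C)C/C=C/C(C)=C/CCc1coc(Cc2ccoc2)c1 | intermediate
19 | prop-2-yn-1-ol | C#CCO | starting material
20 | 4-methyl-2,5-dihydro-1,2-oxamagnesole (chelated (Z)-alkenylmagnesium alkoxide, drawn without coordinated MgBr2) | CC1=C[Mg]OC1 | intermediate (not isolated)
21 | (Z)-3-iodo-2-methylprop-2-en-1-ol | OC/C(C)=C\I | intermediate
22 | (Z)-3-iodo-2-methylprop-2-enal | O=C/C(C)=C\I | intermediate (not isolated)
23 | (Z)-3-iodo-2-methylprop-2-enoic acid | OC(=O)/C(C)=C\I | intermediate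
24 | (1Z,3S,5E,7E)-10-[5-(furan-3-ylmethyl)furan-3-yl]-3,7-dimethyldeca-1,5,7-trien-1-yl (2Z)-3-iodo-2-methylprop-2-enoate | C/C(=C/I)C(=O)O/C=C\[C@@H](C)C/C=C/C(C)=C/CCc1coc(Cc2ccoc2)c1 | intermediate
25 | (5E)-5-[(2S,4E,6E)-9-[5-(furan-3-ylmethyl)furan-3-yl]-2,6-dimethylnona-4,6-dien-1-ylidene]-3-methylfuran-2(5H)-one | CC1=C/C(=C\[C@@H](C)C/C=C/C(C)=C/CCc2coc(Cc3ccoc3)c2)OC1=O | target

**Step count and risks**

Total step count: 15. Longest linear sequence: 12 steps (steps 1–6, 8–11, 14, 15).

Steps most likely to fail:

Step 15 (proposed new method). The alkylpalladium intermediate may eliminate in the wrong direction (loss of the tertiary hydrogen at C2' or β-acyloxy ring opening), insertion through the ester tether may be slow, or palladium hydride re-addition may equilibrate the ylidene geometry. The fallback uses known chemistry, sets out from aldehyde 17 and returns at target 25. 3-Methylfuran-2(5H)-one would be silylated (TMSOTf, Et3N, CH2Cl2, 0 °C) to 3-methyl-2-(trimethylsilyloxy)furan F1. Vinylogous Mukaiyama aldol addition of F1 to 17 (BF3·OEt2, CH2Cl2, −78 °C) should give the 5-(1-hydroxyalkyl)butenolides, from which the 5,1'-unlike diastereomer (5R)-5-[(1S,2S,4E,6E)-9-[5-(furan-3-ylmethyl)furan-3-yl]-1-hydroxy-2,6-dimethylnona-4,6-dien-1-yl]-3-methylfuran-2(5H)-one F2 would be separated by chromatography. Anti-selective dehydration of F2 under Mitsunobu conditions (PPh3, DEAD, THF, 0 °C → rt) should place the chain cis to C4 and give 25.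

Step 14. Markovnikov addition, Z to E isomerisation of the enol ester on the ruthenium catalyst, or catalyst inhibition by the iodoacrylic acid may intervene. The fallback sets out from alkyne 18 and returns at enol ester 24. Rhodium-catalysed trans-hydroboration of 18 ([Rh(cod)Cl]2, P(i-Pr)3, Et3N, pinacolborane, cyclohexane, rt) should give the (Z)-alkenylboronate 2-[(1Z,3S,5E,7E)-10-[5-(furan-3-ylmethyl)furan-3-yl]-3,7-dimethyldeca-1,5,7-trien-1-yl]-4,4,5,5-tetramethyl-1,3,2-dioxaborolane F3. Treatment with KHF2 (MeOH–H2O) would convert it into the potassium (Z)-alkenyltrifluoroborate F4. Copper-mediated oxidative C–O coupling of F4 with acid 23 (Cu(OAc)2, DMAP, 4 Å molecular sieves, air, CH2Cl2, rt; Chan–Lam-type coupling with retention of alkene geometry) should then give 24.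

Step 2. Friedel–Crafts oligomerisation of the bis-furyl cation or acid-induced furan ring opening may compete with hydride transfer. The fallback sets out from carbinol 4 and returns at bromide 5. Oxidation of 4 with MnO2 (CH2Cl2, rt) would give (4-bromofuran-2-yl)(furan-3-yl)methanone F5. Wolff–Kishner reduction through the hydrazone F6 (N2H4·H2O, KOH, diethylene glycol, 130 → 190 °C) would then remove the oxygen under basic conditions without a carbocation and give 5.

Further compounds
F1 | step 15 | 3-methyl-2-(trimethylsilyloxy)furan | Cc1ccoc1O[Si](C)(C)C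
F2 | step 15 | (5R)-5-[(1S,2S,4E,6E)-9-[5-(furan-3-ylmethyl)furan-3-yl]-1-hydroxy-2,6-dimethylnona-4,6-dien-1-yl]-3-methylfuran-2(5H)-one | CC1=C[C@@H](OC1=O)[C@@H](O)[C@@H](C)C/C=C/C(C)=C/CCc1coc(Cc2ccoc2)c1
F3 | step 14 | 2-[(1Z,3S,5E,7E)-10-[5-(furan-3-ylmethyl)furan-3-yl]-3,7-dimethyldeca-1,5,7-trien-1-yl]-4,4,5,5-tetramethyl-1,3,2-dioxaborolane | CC1(C)OB(OC1(C)C)/C=C\[C@@H](C)C/C=C/C(C)=C/CCc1coc(Cc2ccoc2)c1
F4 | step 14 | potassium trifluoro[(1Z,3S,5E,7E)-10-[5-(furan-3-ylmethyl)furan-3-yl]-3,7-dimethyldeca-1,5,7-trien-1-yl]borate | [K+].F[B-](F)(F)/C=C\[C@@H](C)C/C=C/C(C)=C/CCc1coc(Cc2ccoc2)c1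
F5 | step 2 | (4-bromofuran-2-yl)(furan-3-yl)methanone | O=C(c1cc(Br)co1)c1ccoc1
F6 | step 2 | (4-bromofuran-2-yl)(furan-3-yl)methanone hydrazone | NN=C(c1cc(Br)co1)c1ccoc1
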